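A closed, stirred vessel at constant volume and temperature is charged with Q, and D is read as a percent of the charge.

| flask | Q | temperature | remark | time |
|---|---|---|---|---|
| noon | 0.15 M | 0 °C | run made earlier |  |
| spring | 0.22 M | 35 °C | run made earlier |  |
| ash | 0.30 M | 5 °C |  | 40 min |
| maple | 0.30 M | 65 °C |  | 40 min |
| oak | 0.30 M | 25 °C |  | 40 min |
| elm | 0.30 M | 45 °C |  | 40 min |

| noon: time / min | noon: D / % | spring: time / min | spring: D / % |
|---|---|---|---|
| 4.00 | 0 | 2.50 | 11.3 |
| 8.00 | 0 | 5.00 | 31.0 |
| 15.0 | 1.2 | 6.00 | 36.2 |
| 25.0 | 0 | 10.0 | 45.2 |
| 50.0 | 0.1 | 12.0 | 46.1 |

(standard deviation of a reading: 1 percentage point)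



- the flask that comes out highest in amount of D, in percent of the Q charged, or "all alike" when all lie within 1.5 percentage points (ash / maple / oak / elm / all alike)
- D at the end, in percent of the Q charged, ash
- D at the end, in percent of the Q charged, maple
- D at the end, in percent of the Q charged, oak
- D at the end, in percent of the Q charged, elm

*What can you read from the spring run?* It rises and then flattens: D is 45.2% at 10.0 min and 46.1% at 12.0 min, with a scatter of 1 percentage point. I take the mean of these last two readings and call it the spring plateau 45.6%. It is a reading, and it is the large term of my reckoning.

*And the other flasks?* For a flask that I expect to finish in its time, I write the final D as the spring plateau plus a small correction, the offset, and reckon only the offset. A flask that I expect not to finish is outside this scheme, and I place it from the noon run instead.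

*Isn't the charge different?* Yes, [Q] is 0.30 M in the new flasks and 0.22 M in spring. I assume the percent carries over, and that is an assumption.

*Will the flasks get there in time?* Spring needed about 10.0 min at 35 °C, and 40 min is 4.00 times that. So elm and maple, both hotter than spring, should finish. Oak is colder and has that slack to spend, so I put it a little under the plateau. Noon gave 0.1% after 50.0 min, and ash is only slightly warmer, so I put ash near that reading, far less than the plateau.

*Where is the weak spot?* One plateau shows no temperature dependence, so the sign of the offset is unknown. I carry zero for elm and maple, which makes them a tie at 45.6%.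

The forecast gave ash 1.5%, oak 40%, elm 46% and maple 43%, named elm highest, and warned that at the hot end “the plateau may shift or D may be lost”; its maple value lies below my 45.6%.

The flasks give ash 2.01%, oak 42.2%, elm 49.9% and maple 57.7%, so maple comes out highest.

    Q → G (k = 0.117 /min, Ea = 86.0 kJ/mol)
    G → J (k = 0.205 /min, Ea = 90.0 kJ/mol)
    J → D (k = 0.231 /min, Ea = 81.0 kJ/mol)
    D ⇌ E (K = 1.43, k = 0.115 /min, Ea = 95.0 kJ/mol, ΔH = −14.0 kJ/mol)
    (constants at 25 °C)

In maple, D and E relax toward each other with a half-life of 1.64 s, far shorter than the 40 min of the run, and the flask ends at D 57.7% and E 42.3%, which is thermodynamic control. The offset from the spring plateau is 4.3 points in elm and 12 points in maple. The same flask as maple run at 40 °C ends at 47.8%, an offset of 2.2 points.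

(The readings were computed from invented constants, and the scatter is random.)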